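**Assumptions:** Salts are drawn as free bases. The sense of induction in step 4 cannot be predicted, so it is fixed once by X-ray of iodide 6 (iodine anomalous scattering). The route is written for the catalyst antipode that iodinates the pro-S ring; both antipodes are commercial.

**Target check:** There is one stereocentre, C10. CIP order is alkenyl-substituted imidazole > unsubstituted imidazole > CH2 > H, which makes the given SMILES (S). There is one (E)-alkene.

## Retrosynthetic overview

1. Both amides are made last: 13 ⇒ tetraamine 10 + 2 × dibromopyrrolyl trichloromethyl ketone 12.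
2. Hidden symmetry: C10 is stereogenic only because one of two identical 2-aminoimidazol-4-yl rings carries the alkenyl chain. I therefore cut the imidazole C5–alkenyl bond (Suzuki) back to C–I, then to C–H of an achiral bis(2-aminoimidazolyl)methane.
3. Key step: catalytic iodination of one of the two enantiotopic rings creates the stereocentre without forming any bond to it.
4. The achiral core comes from 2 × 2-aminoimidazole + N-Boc-β-aminopropanal (hydroxyalkylation, then dehydrative Friedel–Crafts).
5. No ring is constructed. Both imidazoles enter in steps 1–2 and both pyrroles enter in step 9.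

## Route

**Step 1**
Reactants: 1 2-aminoimidazole hemisulfate; 2 tert-butyl (3-oxopropyl)carbamate
Product: 3 (±)-tert-butyl [3-(2-amino-1H-imidazol-4-yl)-3-hydroxypropyl]carbamate
Conditions: 1 (1.5 equiv = 3 equiv heterocycle), Na2CO3, MeOH–H2O 1:1, Ar, 23 °C, 36 h; crude product with excess 2-aminoimidazole carried on
Reagents that add atoms: none (all heavy atoms come from 1 and 2)
Why: Uncatalysed C4-hydroxyalkylation (enamine-type Friedel–Crafts addition) of free-base 2-aminoimidazole with aliphatic aldehydes is known at near-neutral pH, the Boc group and aldehyde tolerate pH 8–9, and the racemic carbinol centre is erased in step 2.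

**Step 2**
Reactants: 3; 1 2-aminoimidazole hemisulfate
Product: 4 tert-butyl [3,3-bis(2-amino-1H-imidazol-4-yl)propyl]carbamate (achiral)
Conditions: 1 (further 1.5 equiv), AcOH/NaOAc buffer (pH ≈ 4.5), EtOH–H2O, Ar, 60 °C, 24 h
Reagents that add atoms: none (second ring comes from 1)
Why: Dehydrative Friedel–Crafts alkylation of the bis(indolyl)methane type, in which mild acid ionises the carbinol to a 2-aminodiazafulvenium ion that excess 2-aminoimidazole captures at C4; Boc survives and no stereocentre is formed.

**Step 3**
Reactants: 4
Product: 5 di-tert-butyl 4,4'-[3-(Boc-amino)propane-1,1-diyl]bis(2-amino-1H-imidazole-1-carboxylate) (achiral, prochiral at C10)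
Conditions: Boc2O (2.2 equiv), Et3N, DMF, 0→23 °C
Reagents that add atoms: di-tert-butyl dicarbonate, CC(C)(C)OC(=O)OC(=O)OC(C)(C)C
Why: N-carbamoylation of 2-aminoimidazoles takes place on the ring nitrogen remote from the C4 substituent (less hindered, NH2···O=C hydrogen bond), giving one lipophilic regioisomer with C5–H as the only nucleophilic carbon.

**Step 4 (key step)**
Reactants: 5
Product: 6 tert-butyl 2-amino-4-[(1S)-1-(2-amino-1-Boc-imidazol-4-yl)-3-(Boc-amino)propyl]-5-iodoimidazole-1-carboxylate
Conditions: IPy2BF4 (1.15 equiv, suspended solid), TRIP (10 mol %, the enantiomer that delivers the S iodide), Na2CO3 (s), 4 Å MS, toluene–hexane, dark, −20 °C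
Reagents that add atoms: bis(pyridine)iodonium tetrafluoroborate, [I+].c1ccncc1.c1ccncc1.F[B-](F)(F)F
Why: Proposed new method: enantiotopic-group-selective electrophilic aromatic iodination under chiral-anion phase transfer; the iodonium salt is insoluble, so only I+ paired with the lipophilic chiral phosphate is in solution and the racemic background is suppressed; the phosphate hydrogen-bonds to the chain carbamate N–H and a C2–NH2; attack at C5 gives a guanidinium-stabilised σ-complex directly beside the prochiral CH, whose out-of-plane groups (other ring vs chain) are mirror-related in the two rings, so the catalyst pocket selects the pro-S ring and sets (S)-C10; the slight excess of I+ preferentially converts the minor enantiomer (its fast ring is still free) into achiral di-iodide, which raises the ee; closest known reaction types are chiral-phosphate phase-transfer halogenation and peptide- or amino-urea-catalysed desymmetrising ortho-halogenation of diarylmethine bis-phenols.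

**Step 5**
Reactants: 7 tert-butyl prop-2-yn-1-ylcarbamate
Product: 8 tert-butyl [(E)-3-(4,4,5,5-tetramethyl-1,3,2-dioxaborolan-2-yl)allyl]carbamate
Conditions: HBpin (1.3 equiv), Cp2ZrHCl (10 mol %), Et3N (10 mol %), neat, 60 °C
Reagents that add atoms: pinacolborane, CC1(C)OBOC1(C)C
Why: Zr-catalysed syn-hydroboration of a terminal alkyne places boron at the terminus and fixes the (E)-geometry.

**Step 6**
Reactants: 6; 8
Product: 9 tert-butyl 2-amino-4-[(1S)-1-(2-amino-1-Boc-imidazol-4-yl)-3-(Boc-amino)propyl]-5-[(E)-3-(Boc-amino)prop-1-enyl]imidazole-1-carboxylate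
Conditions: 8 (1.5 equiv), SPhos Pd G3 (5 mol %), K3PO4, THF–H2O 10:1, 40 °C
Reagents that add atoms: none beyond 8
Why: Suzuki–Miyaura coupling with retention of alkene geometry, where the biarylphosphine precatalyst handles a di-ortho-substituted iodide and free amidine nitrogens at low temperature, C10–H is not acidic enough to epimerise, and partial loss of ring Boc is harmless because step 7 removes all Boc groups.

**Step 7**
Reactants: 9
Product: 10 4-[(1S)-3-amino-1-(2-amino-1H-imidazol-4-yl)propyl]-5-[(E)-3-aminoprop-1-enyl]-1H-imidazol-2-amine (tetrakis-TFA salt)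
Conditions: TFA–CH2Cl2 1:1, anisole, 0→23 °C, 2 h
Reagents that add atoms: none
Why: Global acidolytic Boc cleavage, during which the N-protonated 2-aminoimidazolium rings resist ipso-protonation (no retro-Friedel–Crafts, no racemisation) and the vinyl-aminoimidazole is stable as its salt.

**Step 8**
Reactants: 11 2,2,2-trichloro-1-(1H-pyrrol-2-yl)ethanone
Product: 12 2,2,2-trichloro-1-(4,5-dibromo-1H-pyrrol-2-yl)ethanone
Conditions: Br2 (2.05 equiv), AcOH, 23 °C
Reagents that add atoms: bromine, BrBr
Why: Electrophilic aromatic bromination, with the 2-acyl group directing both halogens to C4 and C5.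

**Step 9**
Reactants: 10; 12
Product: 13 target (S,E), isolated as the bis-TFA salt
Conditions: 12 (2.1 equiv), Na2CO3, DMF, 23 °C, 12 h; RP-HPLC (MeCN/H2O/0.1 % TFA)
Reagents that add atoms: 12, O=C(c1cc(Br)c(Br)[nH]1)C(Cl)(Cl)Cl (two acyl groups transferred, CHCl3 lost)
Why: Haloform-type acyl transfer from a trichloromethyl ketone acylates only the two primary aliphatic amines, as in oroidin-type end-games where the guanidine-like 2-amino groups stay inert, and it touches neither C10 nor the alkene.

## Compound list

| No. | Name | SMILES | Role |
|---|---|---|---|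
| 1 | 2-aminoimidazole hemisulfate | Nc1ncc[nH]1.Nc1ncc[nH]1.OS(=O)(=O)O | starting material |
| 2 | tert-butyl (3-oxopropyl)carbamate | CC(C)(C)OC(=O)NCCC=O | starting material |
| 3 | (±)-hydroxyalkyl-2-aminoimidazole | CC(C)(C)OC(=O)NCCC(O)c1c[nH]c(N)n1 | intermediate |
| 4 | bis(2-aminoimidazol-4-yl)propyl carbamate | CC(C)(C)OC(=O)NCCC(c1c[nH]c(N)n1)c1c[nH]c(N)n1 | intermediate |
| 5 | tri-Boc prochiral core | CC(C)(C)OC(=O)NCCC(c1cn(C(=O)OC(C)(C)C)c(N)n1)c1cn(C(=O)OC(C)(C)C)c(N)n1 | intermediate |
| 6 | (S)-mono-iodide | CC(C)(C)OC(=O)n1cc(nc1N)[C@H](CCNC(=O)OC(C)(C)C)c1nc(N)n(C(=O)OC(C)(C)C)c1I | intermediate |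
| 7 | N-Boc-propargylamine | C#CCNC(=O)OC(C)(C)C | starting material |
| 8 | (E)-3-(Boc-amino)propenyl-Bpin | CC(C)(C)OC(=O)NC/C=C/B1OC(C)(C)C(C)(C)O1 | intermediate |
| 9 | (S,E)-tetra-Boc coupled product | CC(C)(C)OC(=O)n1cc(nc1N)[C@H](CCNC(=O)OC(C)(C)C)c1nc(N)n(C(=O)OC(C)(C)C)c1/C=C/CNC(=O)OC(C)(C)C | intermediate |
| 10 | (S,E)-tetraamine | Nc1ncc([C@H](CCN)c2[nH]c(N)nc2/C=C/CN)[nH]1 | intermediate |
| 11 | 2-(trichloroacetyl)pyrrole | O=C(c1ccc[nH]1)C(Cl)(Cl)Cl | starting material |
| 12 | 4,5-dibromo-2-(trichloroacetyl)pyrrole | O=C(c1cc(Br)c(Br)[nH]1)C(Cl)(Cl)Cl | intermediate |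
| 13 | CID11411715 | Nc1ncc([C@H](CCNC(=O)c2cc(Br)c(Br)[nH]2)c2[nH]c(N)nc2/C=C/CNC(=O)c2cc(Br)c(Br)[nH]2)[nH]1 | target |

## Step count and risks

**Total steps:** 9
**Longest linear sequence:** 7 (steps 1, 2, 3, 4, 6, 7, 9)

**Three steps most likely to fail:**

1. **Step 4.** The ee or the mono/di selectivity of the desymmetrising iodination may be poor.
   - Fallback: give up asymmetric catalysis. Mono-iodinate racemically (NIS, 0.9 equiv) and separate the enantiomers by preparative chiral SFC.
   - Return the wrong enantiomer and the di-iodide to achiral 5 by hydrodeiodination (Pd/C, HCO2NH4) and recycle. This resolution loop loses no material because the precursor is achiral.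
2. **Step 2.** The problems could be oligomerisation, elimination to the vinyl-aminoimidazole, or slow capture of the cation.
   - Fallback: build both imidazoles de novo in two directions.
   - Ozonolyse tert-butyl [2-(cyclopent-3-en-1-yl)ethyl]carbamate to the 3-substituted glutaraldehyde, α-brominate both arms, and condense twice with N-Boc-guanidine. This gives 5 directly.
3. **Step 6.** The C5–I bond is hindered, flanked by N-Boc and the branched carbon, so protodeiodination may compete.
   - Fallback: couple the sterically undemanding sp partner instead, by Sonogashira reaction of 6 with alkyne 7.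
   - Set the (E)-alkene afterwards by Ru-catalysed trans-hydrosilylation and protodesilylation.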